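The data were computed for substances that don't exist, noise included.

Late in a flask, the target that stands is what the enzyme has made, times the fraction of it still left. So this reckoning works with fractions left.

in all of them: starting material 0.10 M; enzyme 0.56 µM
- south: second substrate 0.050 M; protic impurity 0.75 mM; run made earlier
- south-east: second substrate 0.050 M; protic impurity 2.7 mM; run made earlier
- Saturday's: second substrate 0.0500 M; protic impurity 0.600 mM; time 20 min
- Wednesday's: second substrate 0.0500 M; protic impurity 1.20 mM; time 20 min
- Monday's: second substrate 0.0500 M; protic impurity 2.50 mM; time 20 min
- Tuesday's: second substrate 0.0500 M; protic impurity 5.00 mM; time 20 min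
- Friday's: second substrate 0.0500 M; protic impurity 10.0 mM; time 20 min

| run | time / min | target / % | starting material / % |
|---|---|---|---|
| south | 0.833 | 1.3 | 98.4 |
| south | 1.50 | 1.7 | 97.5 |
| south | 3.00 | 5.6 | 93.2 |
| south | 5.00 | 8.4 | 90.9 |
| south | 10.0 | 10.9 | 83.3 |
| south-east | 2.00 | 3.7 | 95.9 |
| south-east | 4.00 | 6.9 | 91.8 |
| south-east | 6.00 | 8.2 | 89.0 |
| south-east | 8.00 | 9.6 | 84.9 |
| south-east | 10.0 | 11.3 | 83.0 |

(readings scatter by 0.5 percentage points)

- percentages count the starting material that a species holds: one spent catalyst or side product counts as two
- candidate steps: starting material + enzyme <-> complex A; complex A -> enzyme + target; second substrate + enzyme <-> complex B; complex B -> enzyme + second product; second substrate + protic impurity -> quenched substrate; 2 complex A -> spent catalyst; starting material + target -> side product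
- "hardly changes" means that all values lie within two and a half points (for a concentration: within two and a half percent of the largest)

* amount of target at the end, in percent of the starting material charged for Saturday's, Wednesday's, Monday's, Tuesday's, Friday's, in this order
* how that number moves from the first to the last of them (rises all the way / falls all the way / rises, then falls / falls, then rises / hardly changes)

The south-east run serves here: its times are evenly spaced. One side product consumes one target and counts double in percent. At 10.0 min that run lacks 5.70% from its balance, so 2.85% of target has been destroyed and gross target stands at 14.1%.

Target averaged 6.81% over that time, while starting material stayed near 91.5%. The loss of target is therefore pseudo-first-order, with a constant of 0.0419 min⁻¹. That gives the half-life of target against starting material, 16.6 min, read at that level of starting material and scaling inversely with it.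

Next comes the making. Two complex A destroy each other, so the reciprocal of the rate should climb in a straight line. Gross rate reads 0.0189 min⁻¹ around 2.00 min and 0.0114 min⁻¹ around 8.00 min, as fractions of the charge. The slope of the reciprocal is 5.82. Carried forward, it adds 7.91% of gross target by 20 min.

Now the fractions left. Target present at 10.0 min keeps 65.8%, and new target, on average younger, keeps 81.1%. So 13.9% should stand at 20 min.

The weak link is the step to 10.0 mM of impurity, beyond the runs. Those runs read 10.9% and 11.3% at 10.0 min, with a scatter of 0.5 percentage points, which bounds little. The charge bounds more: Friday's impurity can quench 20.0% of the second substrate. The two runs stand within scatter of each other, so the row is committed, as a judgement, as flat near 13.9%.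

The forecast gives 15% falling to 14.8%, hardly changes, since “the row stays flat”.

The flask gives 12.8% at 0.600 mM and 12.8% at 10.0 mM: hardly changes.

    starting material + enzyme ⇌ complex A (K = 29.0 L mol⁻¹, k = 1.20 × 10⁵ L mol⁻¹ s⁻¹)
    complex A → enzyme + target (k = 98.0 s⁻¹)
    second substrate + enzyme ⇌ complex B (K = 120 L mol⁻¹, k = 22000 L mol⁻¹ s⁻¹)
    complex B → enzyme + second product (k = 2700 s⁻¹)
    second substrate + protic impurity → quenched substrate (k = 0.600 L mol⁻¹ s⁻¹)
    2 complex A → spent catalyst (k = 4600 L mol⁻¹ s⁻¹)
    starting material + target → side product (k = 0.00910 L mol⁻¹ s⁻¹)

That stands 1.1 points below the reckoning. Removing the quench makes no difference to Friday's target. Scaled to starting material at 70.7% on Friday's at 20.0 min, the half-life read from the south-east run reckons to 21.5 min, an estimate that carries the scatter of those readings. In Saturday's flask at 200 min, starting material is down to 10.2%, the same scaling reckons to 149 min, and target stands at 9.23%.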